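**Str​ategy.** The route rests on disconnecting the C4–C4a bond (ketone carbon to arene) of the 2,2-dimethylchroman-4-one half, together with the neighbouring C8a–O1 bond. An aryne, 3,5-dimethoxy-4-methylbenzyne, released from an ortho-silylaryl triflate, takes up the sodium alkoxide of methyl 3-hydroxy-3-methylbutanoate in one operation. Oxygen adds at C8a and the resulting C4a carbanion acylates the ester, closing the pyranone ring. The step exploits the adjacent pair C8a/C4a of ring B (the chromanone arene) and the C5 oxygen beside C4a, which steers the nucleophile to C8a. Demethylation, then a Mannich/ortho-quinone methide coupling at C8 with the acylphloroglucinol (ring A), installs the methylene bridge.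

Key step: step 4

Remark: the target has no stereocentre and no stereogenic double bond, so no step has to set configuration; chromanone numbering (O1, C2, C3, C4, C4a, C5 to C8, C8a) is used for ring B and its pyranone ring.

Step 1
Reactants: 1 2,6-dimethoxytoluene (1,3-dimethoxy-2-methylbenzene)
Product: 3 3,5-dimethoxy-4-methylphenol, via aryl pinacol boronate 2 (not isolated)
Conditions: HBpin (1.5 equiv), [Ir(OMe)(cod)]2 (1.5 mol %), dtbpy (3 mol %), THF, 80 °C; then Oxone (2KHSO5·KHSO4·K2SO4), acetone/H2O, rt
Reagents that add atoms: pinacolborane, CC1(C)OBOC1(C)C (boron group carried only in 2); potassium peroxymonosulfate KHSO5, [K+].[O-]S(=O)(=O)OO (phenol oxygen)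
Why: Iridium-catalysed C–H borylation is sterically controlled and should take the only ring C–H without an ortho substituent (para to the methyl group), and the aryl boronate is then oxidised in the same pot to the phenol (one-pot C–H borylation/oxidation).

Step 2
Reactants: 3 3,5-dimethoxy-4-methylphenol
Product: 4 2-bromo-3,5-dimethoxy-4-methylphenol
Conditions: NBS (1.0 equiv), CH2Cl2, −78 °C → 0 °C
Reagents that add atoms: N-bromosuccinimide, BrN1C(=O)CCC1=O
Why: Electrophilic aromatic bromination; the two free positions are equivalent by symmetry and ortho to the hydroxyl, and the para position is blocked by the methyl group, so one equivalent of NBS at low temperature should give a single monobromide.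

Step 3
Reactants: 4 2-bromo-3,5-dimethoxy-4-methylphenol
Product: 7 3,5-dimethoxy-4-methyl-2-(trimethylsilyl)phenyl trifluoromethanesulfonate, via silyl ether 5 (not isolated), via lithium silylphenoxide 6 (not isolated)
Conditions: HMDS, THF, 65 °C, then evaporation; n-BuLi, THF, −78 °C; Tf2O, −78 °C → rt
Reagents that add atoms: hexamethyldisilazane, C[Si](C)(C)N[Si](C)(C)C; trifluoromethanesulfonic anhydride, FC(F)(F)S(=O)(=O)OS(=O)(=O)C(F)(F)F
Why: Standard preparation of an ortho-silylaryl triflate: O-silylation gives 5, bromine–lithium exchange is followed at once by an anionic 1,3 O-to-C silyl shift (retro-Brook rearrangement) to phenoxide 6, and this is triflated on oxygen.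

Step 4
Reactants: 7 3,5-dimethoxy-4-methyl-2-(trimethylsilyl)phenyl trifluoromethanesulfonate; 8 methyl 3-hydroxy-3-methylbutanoate
Product: 12 5,7-dimethoxy-2,2,6-trimethylchroman-4-one, via sodium alkoxide 9 (not isolated), via aryne 10 (not isolated), via aryl anion 11 (not isolated)
Conditions: 8 (2 equiv), NaH (2 equiv), THF, 0 °C; then 7, CsF (3 equiv), 18-crown-6, THF, 0 °C → rt; aq. NH4Cl
Reagents that add atoms: none
Why: Proposed new method: fluoride removes the silyl group of 7 with loss of triflate to give aryne 10; alkoxide 9 adds through oxygen to the aryne carbon that carried the triflate (future C8a), leaving the carbanion of 11 on the carbon between the new ether oxygen and the methoxy group (future C4a); this carbanion attacks the ester carbonyl and expels methoxide, which forms the C4–C4a bond and closes the pyranone ring by a 6-exo-trig addition–elimination. The closest known reaction type is the aryne annulation of salicylate esters to xanthones (O-arylation, then intramolecular acylation of the aryl anion), and what is new is an aliphatic tertiary β-hydroxy ester as the partner. The regiochemistry needed, oxygen at C8a and carbon at C4a, is secured by the C5 methoxy group beside the triple bond: its inductive pull distorts the aryne so that the nucleophile attacks the remote carbon, the charge ends on the carbon next to oxygen, and the remote carbon (next to C8–H) is also the less hindered one. Acylation must outrun protonation of 11, which is secured by using the fully preformed sodium alkoxide so that the flask holds no O–H proton; ortho-aryl anions of this kind are known to add to ester carbonyls even in strained four-membered mode, so the six-membered closure should also outrun removal of an α-proton. Retro-aldol cleavage of 9 and capture of 10 by the released methoxide are the side reactions to be held down by low temperature and the excess of 9. No stereocentre is formed.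

Step 5
Reactants: 12 5,7-dimethoxy-2,2,6-trimethylchroman-4-one
Product: 13 5,7-dihydroxy-2,2,6-trimethylchroman-4-one
Conditions: BBr3 (4 equiv), CH2Cl2, −78 °C → rt; then H2O
Reagents that add atoms: none
Why: Lewis-acid cleavage of aryl methyl ethers; the C5 methyl ether should go first through chelation of boron between O5 and the C4 carbonyl, excess BBr3 should take the C7 methyl ether, and low temperature with short exposure is meant to leave the C2–O1 bond of the pyranone ring closed.

Step 6
Reactants: 14 2-methylphloroglucinol (2-methylbenzene-1,3,5-triol)
Product: 15 1-(2,4,6-trihydroxy-3-methylphenyl)-2-methylpropan-1-one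
Conditions: isobutyryl chloride (1.05 equiv), AlCl3 (4 equiv), PhNO2/CH2Cl2, 0 °C → rt; aq. HCl
Reagents that add atoms: isobutyryl chloride, CC(C)C(Cl)=O
Why: Friedel–Crafts C-acylation of a phloroglucinol; the two free ring positions are equivalent and the first acyl group deactivates the ring toward a second acylation.

Step 7
Reactants: 13 5,7-dihydroxy-2,2,6-trimethylchroman-4-one; 15 1-(2,4,6-trihydroxy-3-methylphenyl)-2-methylpropan-1-one
Product: 18 CNP0186856.0 (target), via Mannich base 16 (not isolated), via ortho-quinone methide 17 (not isolated)
Conditions: Me2N=CH2+ I− (1.0 equiv), NaOAc, MeCN, rt; then 15 (1.5 equiv), 80 °C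
Reagents that add atoms: N,N-dimethylmethyleneiminium iodide (Eschenmoser's salt), C=[N+](C)C.[I-]
Why: Mannich reaction at C8, the only free ring carbon of 13, then thermal loss of dimethylamine to ortho-quinone methide 17, which should take up the single free ring carbon of 15 in a Michael-type addition with rearomatisation; since 13 is consumed before 15 is added, the methylene group can only bridge ring B to ring A.

**Compound list**

1 | 2,6-dimethoxytoluene (1,3-dimethoxy-2-methylbenzene) | COc1cccc(OC)c1C | starting material
2 | 2-(3,5-dimethoxy-4-methylphenyl)-4,4,5,5-tetramethyl-1,3,2-dioxaborolane | COc1cc(B2OC(C)(C)C(C)(C)O2)cc(OC)c1C | intermediate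
3 | 3,5-dimethoxy-4-methylphenol | COc1cc(O)cc(OC)c1C | intermediate
4 | 2-bromo-3,5-dimethoxy-4-methylphenol | COc1cc(O)c(Br)c(OC)c1C | intermediate
5 | (2-bromo-3,5-dimethoxy-4-methylphenoxy)trimethylsilane | COc1cc(O[Si](C)(C)C)c(Br)c(OC)c1C | intermediate
6 | lithium 3,5-dimethoxy-4-methyl-2-(trimethylsilyl)phenoxide | COc1cc([O-])c([Si](C)(C)C)c(OC)c1C.[Li+] | intermediate
7 | 3,5-dimethoxy-4-methyl-2-(trimethylsilyl)phenyl trifluoromethanesulfonate | COc1cc(OS(=O)(=O)C(F)(F)F)c([Si](C)(C)C)c(OC)c1C | intermediate
8 | methyl 3-hydroxy-3-methylbutanoate | COC(=O)CC(C)(C)O | starting material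
9 | sodium 4-methoxy-2-methyl-4-oxobutan-2-olate | COC(=O)CC(C)(C)[O-].[Na+] | intermediate
10 | 3,5-dimethoxy-4-methylbenzyne (1,2-didehydro-3,5-dimethoxy-4-methylbenzene) | COC1=C(C)C(OC)=CC#C1 | intermediate
11 | methyl 3-(3,5-dimethoxy-4-methyl-2-sodiophenoxy)-3-methylbutanoate (aryl anion, sodium salt) | COC(=O)CC(C)(C)Oc1cc(OC)c(C)c(OC)[c-]1.[Na+] | intermediate
12 | 5,7-dimethoxy-2,2,6-trimethylchroman-4-one | COc1cc2OC(C)(C)CC(=O)c2c(OC)c1C | intermediate
13 | 5,7-dihydroxy-2,2,6-trimethylchroman-4-one | Cc1c(O)cc2OC(C)(C)CC(=O)c2c1O | intermediate
14 | 2-methylphloroglucinol (2-methylbenzene-1,3,5-triol) | Cc1c(O)cc(O)cc1O | starting material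
15 | 1-(2,4,6-trihydroxy-3-methylphenyl)-2-methylpropan-1-one | CC(C)C(=O)c1c(O)cc(O)c(C)c1O | intermediate
16 | 8-[(dimethylamino)methyl]-5,7-dihydroxy-2,2,6-trimethylchroman-4-one | CN(C)Cc1c(O)c(C)c(O)c2C(=O)CC(C)(C)Oc12 | intermediate
17 | 5-hydroxy-2,2,6-trimethyl-8-methylidene-2,3-dihydrochromene-4,7-dione (ortho-quinone methide of ring B) | C=C1C(=O)C(C)=C(O)C2=C1OC(C)(C)CC2=O | intermediate
18 | CNP0186856.0: 5,7-dihydroxy-2,2,6-trimethyl-8-[[2,4,6-trihydroxy-3-methyl-5-(2-methylpropanoyl)phenyl]methyl]chroman-4-one | Cc1c(O)c(Cc2c(O)c(C)c(O)c3c2OC(C)(C)CC3=O)c(O)c(C(=O)C(C)C)c1O | target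

**Step count.** Total: 7 steps. Longest linear sequence: 6 steps (steps 1, 2, 3, 4, 5 and 7); step 6 is the convergent branch.

**Steps most likely to fail**

Step 4 (Proposed new method). The aryl anion may be quenched before it reaches the ester carbonyl, either by taking a proton from the ester α-CH2 (after which the aryloxide is lost by β-elimination) or from adventitious proton sources. The alkoxide may also fragment by retro-aldol reaction, or simply add too slowly to the aryne. The fallback uses known chemistry, sets out from 7 and comes back at 12. Compound 7 is heated with 3,3-dimethylacrylic acid and CsF in THF (sealed tube, 65–125 °C). The carboxylate adds to the same aryne carbon, the aryl anion attacks the carboxyl carbon, and the aryne is formally inserted into the C–O bond of the acid. This known aryne insertion into carboxylic acids should give 1-(6-hydroxy-2,4-dimethoxy-3-methylphenyl)-3-methylbut-2-en-1-one F1. Its single free phenol then closes onto the enone by oxa-Michael addition, in the same pot or with MsOH, to give 12. The ring is then closed through O1–C2, but the regiochemistry is fixed by the same methoxy group.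

Step 7. Aminomethylation of the acyl-deactivated ring B may be slow, the ortho-quinone methide may condense with itself, or methylene transfer (retro-Mannich) may lead to symmetrical dimers. The fallback exchanges the roles of the two halves, sets out from 15 and comes back at 18. Compound 15 is aminomethylated with Eschenmoser's salt and NaOAc in MeCN at rt to the isolated Mannich base 1-[3-[(dimethylamino)methyl]-2,4,6-trihydroxy-5-methylphenyl]-2-methylpropan-1-one F2. F2 is then heated with 13 in 1,4-dioxane at 100 °C. Loss of dimethylamine now generates the ortho-quinone methide on ring A, and C8 of 13 (activated by the C7 hydroxyl and O1) acts as the nucleophile to give 18.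

Step 5. The Lewis acid may open the pyranone ring by retro-oxa-Michael reaction, and reclosure through the freed C5 hydroxyl would move the ring methyl group from C6 to C8. Cleavage of the unchelated C7 methyl ether may also stay incomplete. The fallback gives up the methyl ethers altogether, sets out from 14 and comes back at 13. Compound 14 is condensed with 3,3-dimethylacrylic acid in BF3·OEt2 at 70 °C, a known one-step chromanone synthesis. Friedel–Crafts acylation should give 1-(2,4,6-trihydroxy-3-methylphenyl)-3-methylbut-2-en-1-one F3, which closes by oxa-Michael addition through either ortho hydroxyl. The product is 13 beside its regioisomer 5,7-dihydroxy-2,2,8-trimethylchroman-4-one F4, and 13 is separated by chromatography. This fallback bypasses the aryne step and loses its regiocontrol.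

**Further compounds**

F1 | step 4 | 1-(6-hydroxy-2,4-dimethoxy-3-methylphenyl)-3-methylbut-2-en-1-one | CC(C)=CC(=O)c1c(O)cc(OC)c(C)c1OC
F2 | step 7 | 1-[3-[(dimethylamino)methyl]-2,4,6-trihydroxy-5-methylphenyl]-2-methylpropan-1-one | CC(C)C(=O)c1c(O)c(C)c(O)c(CN(C)C)c1O
F3 | step 5 | 1-(2,4,6-trihydroxy-3-methylphenyl)-3-methylbut-2-en-1-one | CC(C)=CC(=O)c1c(O)cc(O)c(C)c1O
F4 | step 5 | 5,7-dihydroxy-2,2,8-trimethylchroman-4-one | Cc1c(O)cc(O)c2C(=O)CC(C)(C)Oc12
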